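**Conventions.** Ring A: C1 (OMe), C2 (H), C3 (ether oxygen), C4 (acetyl), C5 (OH), C6 (CH3). Ring B: C1' (ether oxygen), C2' (OH), C3' (CH3), C4' (OMe), C5' (acetyl), C6' (OH).

Remark on the chemistry: the target is achiral and has no stereocentre; the only stereodescriptor in the route is the enol ether geometry of the transient intermediate 9, which is inherited from a ring.

Compound key: 1 4-methoxy-6-methyl-2-pyrone; 2 its 3-bromide; 3 the 3-bromo-6-bromomethyl pyrone; 4 2,6-dimethoxytoluene; 5 aryl pinacol boronate; 6 3,5-dimethoxy-4-methylphenol; 7 bromopyrone aryl ether; 8 methylpyrone aryl ether; 9 open-chain keto ester; 10 diaryl ether resorcinol; 11 bis-acetyl compound; 12 leprolomin.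

## The problem

Leprolomin is a diaryl ether of two isomeric C-methylated, mono-O-methylated phloroacetophenone rings, so the task is one of connectivity and regiochemistry only. The hardest bond is O–C1': C1' lies in a hexasubstituted ring between the two hydroxyl-bearing carbons C2' and C6', and on the other side the oxygen sits ortho to the C4 acetyl group. Joining two finished aryl partners at this bond would be doubly ortho-hindered, electron-rich on both sides, and would need the flanking hydroxyls protected. The second difficulty is telling the oxygens apart: ring A has its methoxy group para to the acetyl (C1), while ring B has it ortho to the acetyl, wedged between C3' and C5'. Methylation of a ring B triphenol would go to the wrong oxygen (C2', para to the acetyl and not chelated). The feature that opens a way is that C2', C4' and C6' are the 1,3,5-oxygens of a phloroglucinol with C1' between two of them. Ring B is therefore the enol form of a 2-aryloxycyclohexane-1,3,5-trione monomethyl enol ether, and the run C2'–C3'(CH3)–C4'(OMe)–C5'–C6' is, atom for atom, C2–C6 of a 4-methoxy-3-methyl-2-pyrone with C1' as the carbon of its 6-methyl group. Sensitive points are the oxidisable electron-rich rings, the methoxy groups ortho to a ketone (Lewis acids), and any aryloxymethyl ketone carbanion next to an ortho-acetyl group, which would close to a benzofuran.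

## Retrosynthesis

**12 to 11.** The C5 hydroxyl of ring A is traced back to a methyl ether. The alternative of carrying a free C5–OH would make the ring A unit unsymmetrical, with two different phenolic oxygens for ether formation and two different C–H sites for acetylation. With the methyl ether the ring A unit is the mirror-symmetric 3,5-dimethoxy-4-methylphenyl group, and both choices disappear. The forward reaction must cleave only the methoxy group ortho to the ring A ketone, sparing C1–OMe (para) and C4'–OMe of ring B.

**11 to 10.** Both aryl–acetyl bonds (C4–CO and C5'–CO) are cut. Ring A cannot carry its acetyl earlier, because the key step passes through a carbanion of the type ArO–CH–C(=O), which would undergo aldol closure onto an ortho-acetyl group (Rap–Stoermer-type benzofuran formation). Ring B cannot carry it in the pyrone without creating a triacylmethane. The precursor 10 has one free position on ring B (C5') and two equivalent ones on ring A, so a double Friedel–Crafts acetylation has no regiochemical choice.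

**10 to 8 (key disconnection).** The C1'–C2' bond of ring B is cut, which turns C2' into a lactone carbonyl and the C6' oxygen into the ring oxygen of a 2-pyrone. Cutting O–C1' directly would leave the hindered aryl–aryl ether coupling. The other Claisen cut, C4'–C5', would make C4' an ester carbon and hence a hydroxyl, not the required methoxy. Pyrone 8 already holds the C3' methyl and the C4' methoxy group, and the diaryl ether oxygen has become the oxygen of an ordinary CH2–OAr ether. The forward reaction needs methoxide to open the lactone to keto ester 9 and the C1' carbanion to close onto the ester, with no other electrophile in reach.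

**8 to 7 to 3 + 6.** The C3'–CH3 bond is cut (Suzuki–Miyaura methylation of bromide 7), then the CH2–O bond (Williamson ether synthesis from bromide 3 and phenol 6). The methyl group is introduced after the side-chain bromination so that the radical step meets only one methyl group. Phenol 6 is symmetric, so the ether oxygen is unambiguous.

**3 to 2 to 1, and 6 to 4.** Dibromide 3 comes from commercial pyrone 1 by ionic bromination at C3 (2) and radical bromination of the 6-methyl group. Phenol 6 comes from commercial 2,6-dimethoxytoluene 4 by sterically controlled C–H borylation (boronate 5) and oxidation.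

## Roads not taken

**Alternative 1:** Cut O–C1' between two finished acetophenone halves (the most obvious route). The forward step is an Ullmann-type coupling of the ring A phenol 1-(2,6-dihydroxy-4-methoxy-3-methylphenyl)ethan-1-one A1 with the ring B bromide 1-[2,4-bis(benzyloxy)-3-bromo-6-methoxy-5-methylphenyl]ethan-1-one A2 to give the dibenzyl ether A3, then hydrogenolysis to 12. A2 is a hexasubstituted, electron-rich aryl bromide with two ortho benzyloxy groups, and A1 is a chelated ortho-acyl phenol with two competing hydroxyls. A2 also needs its own regiocontrolled assembly, including the awkward C4' methoxy group, plus protection and deprotection. The chosen plan forms the same C–O bond by an SN2 reaction at a primary carbon and needs no protecting group on ring B.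

**Alternative 2:** Cut C1'–C2' and C5'–C6' in an intermolecular version of the pyrone idea. The ester enolate of methyl 2-(3,5-dimethoxy-4-methylphenoxy)acetate A4 would attack the lactone carbonyl of 4-methoxy-3,6-dimethyl-2H-pyran-2-one A5 to give the open chain A6, whose C5' carbon would close onto the ester to give A7 with the ring B acetyl already in place. The enolate can attack C2, C4 or C6 of A5, or simply deprotonate its 6-methyl group. In A6 the ester to be attacked belongs to a 2-aryloxy β-keto ester whose C1'–H is the most acidic proton, so the electrophile is present as an unreactive enolate. Ring A would still need its acetyl group and demethylation, so only one C–C bond formation is saved.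

**Alternative 3:** Cut O–C1' by a biomimetic oxidative (anodic) coupling of phenol A1 with 1-(4,6-dihydroxy-2-methoxy-3-methylphenyl)ethan-1-one A8, giving 12 in one step. Both partners are oxidised at similar potentials, so homo- and cross-coupling compete. Phloroglucinol-derived radicals couple at carbon as readily as at oxygen, A1 offers two hydroxyls, and 12 is at least as oxidisable as its precursors. Nothing in the substrates directs bond formation to O(C3)–C1', whereas in the chosen plan that bond is fixed by covalent construction.

Key step: step 6

## Steps

Step 1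
Reactants: 1 4-methoxy-6-methyl-2H-pyran-2-one
Product: 2 3-bromo-4-methoxy-6-methyl-2H-pyran-2-one
Conditions: NBS, MeCN, rt, dark
Reagents that add atoms: N-bromosuccinimide, O=C1CCC(=O)N1Br
Why: Electrophilic bromination at C3, the α-carbon of the push–pull β-methoxy enoate and the most nucleophilic ring position of a 4-methoxy-2-pyrone; the bromide is the later handle for the C3' methyl group.

Step 2
Reactants: 2 3-bromo-4-methoxy-6-methyl-2H-pyran-2-one
Product: 3 3-bromo-6-(bromomethyl)-4-methoxy-2H-pyran-2-one
Conditions: NBS, AIBN (cat.), PhCF3, 85 °C
Reagents that add atoms: N-bromosuccinimide, O=C1CCC(=O)N1Br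
Why: Wohl–Ziegler bromination; the 6-methyl group is the only sp3 C–H site and its radical is delocalised through the pyrone diene onto the lactone carbonyl, as in the known bromination of the parent 4-methoxy-6-methyl-2-pyrone.

Step 3
Reactants: 4 1,3-dimethoxy-2-methylbenzene (2,6-dimethoxytoluene)
Product: 6 3,5-dimethoxy-4-methylphenol, via pinacol boronate 5 (not isolated)
Conditions: B2pin2, [Ir(OMe)(cod)]2 (cat.), 4,4'-di-tert-butyl-2,2'-bipyridine (cat.), THF, 80 °C; then KHSO5 (as 2KHSO5·KHSO4·K2SO4), acetone/H2O, rt
Reagents that add atoms: potassium peroxymonosulfate, [K+].[O-]S(=O)(=O)OO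
Why: Iridium-catalysed C–H borylation is sterically controlled and takes the only C–H bond without an ortho substituent (para to the methyl group); one-pot oxidation of the C–B bond gives the phenol at the same position.

Step 4
Reactants: 3 3-bromo-6-(bromomethyl)-4-methoxy-2H-pyran-2-one; 6 3,5-dimethoxy-4-methylphenol
Product: 7 3-bromo-6-[(3,5-dimethoxy-4-methylphenoxy)methyl]-4-methoxy-2H-pyran-2-one
Conditions: K2CO3, acetone, rt to 45 °C
Reagents that add atoms: none
Why: Williamson ether synthesis by SN2 displacement at a primary, pyrone-activated bromide; the phenol is symmetric so only one ether can form, and the vinylic C3–Br and C4–OMe bonds are inert to phenoxide under carbonate conditions.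

Step 5
Reactants: 7 3-bromo-6-[(3,5-dimethoxy-4-methylphenoxy)methyl]-4-methoxy-2H-pyran-2-one
Product: 8 6-[(3,5-dimethoxy-4-methylphenoxy)methyl]-4-methoxy-3-methyl-2H-pyran-2-one
Conditions: trimethylboroxine, Pd(PPh3)4 (cat.), K2CO3, 1,4-dioxane, 100 °C
Reagents that add atoms: trimethylboroxine, CB1OB(C)OB(C)O1
Why: Suzuki–Miyaura methylation; zerovalent palladium inserts into the C3–Br bond of the α-bromo enoate, methyl is transferred from boron and reductive elimination installs the future C3' methyl group, a coupling type established for 3-bromo-2-pyrones.

Step 6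
Reactants: 8 6-[(3,5-dimethoxy-4-methylphenoxy)methyl]-4-methoxy-3-methyl-2H-pyran-2-one
Product: 10 2-(3,5-dimethoxy-4-methylphenoxy)-5-methoxy-4-methylbenzene-1,3-diol, via open-chain keto ester 9 (not isolated)
Conditions: NaOMe (5 equiv), MeOH, sealed vessel, argon, 120 to 185 °C; then aq. HCl
Reagents that add atoms: none
Why: Base-mediated ring transformation of a 4-methoxy-2-pyrone into a phloroglucinol monomethyl ether, the closest known case being the 6-methyl pyrone without the aryloxy group under the same sodium methoxide conditions. Methoxide adds to the lactone carbonyl (C2') and the enol ester opens to keto ester 9, in which the ester carbon and the C5' methylene are held cis on the C3'=C4' enol ether because that geometry comes from the ring. The C5' methylene is the more acidic site but its anion can only revert, whereas the carbanion at C1', acidified by the C6' ketone and the aryloxy oxygen, attacks the ester carbon C2' in a 6-(enolendo)-exo-trig Claisen (Dieckmann) closure; loss of methoxide and enolisation give the aromatic ring, and phenoxide formation makes the sequence irreversible. O-acylation by the enolate oxygen only regenerates 8 and is harmless. No stereocentre is formed. The selectivity required is C-acylation at C1' in preference to any other carbonyl chemistry, and the substrate secures it: ring A carries no acetyl group at this stage, so benzofuran formation is impossible and the ester is the only electrophile within reach. The pyrone delivers C3' with its methyl and C4' with its methoxy group, so the product has the ether oxygen between two free hydroxyls without any protecting group.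

Step 7
Reactants: 10 2-(3,5-dimethoxy-4-methylphenoxy)-5-methoxy-4-methylbenzene-1,3-diol
Product: 11 1-[3-(2-acetyl-3,5-dimethoxy-4-methylphenoxy)-2,4-dihydroxy-6-methoxy-5-methylphenyl]ethan-1-one
Conditions: Ac2O, BF3·OEt2, CH2Cl2, 0 to 40 °C; then K2CO3, MeOH/H2O, rt
Reagents that add atoms: acetic anhydride, CC(=O)OC(C)=O
Why: Double Friedel–Crafts acetylation of two phloroglucinol-type rings; ring B has a single free position (C5') and ring A two positions equivalent by symmetry, the first acetyl group deactivating ring A against a second; the basic work-up cleaves any aryl acetate and the boron chelate.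

Step 8
Reactants: 11 1-[3-(2-acetyl-3,5-dimethoxy-4-methylphenoxy)-2,4-dihydroxy-6-methoxy-5-methylphenyl]ethan-1-one
Product: 12 leprolomin, 1-[3-(2-acetyl-3-hydroxy-5-methoxy-4-methylphenoxy)-2,4-dihydroxy-6-methoxy-5-methylphenyl]ethan-1-one
Conditions: BCl3 (3.5 equiv), CH2Cl2, −78 to 0 °C; then H2O
Reagents that add atoms: none
Why: Chelation-controlled demethylation ortho to an aryl ketone; boron bound to the ring A carbonyl bridges to the C5 methoxy oxygen and chloride removes the methyl group, while C1–OMe (para) is untouched and C4'–OMe is spared because the ring B carbonyl is already locked in a boron chelate with the C6' oxygen, as in the known stop at the mono-phenol stage for 2,6-dimethoxyaryl ketones.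

## Compound list

1 | 4-methoxy-6-methyl-2H-pyran-2-one | COc1cc(C)oc(=O)c1 | starting material
2 | 3-bromo-4-methoxy-6-methyl-2H-pyran-2-one | COc1cc(C)oc(=O)c1Br | intermediate
3 | 3-bromo-6-(bromomethyl)-4-methoxy-2H-pyran-2-one | COc1cc(CBr)oc(=O)c1Br | intermediate
4 | 1,3-dimethoxy-2-methylbenzene (2,6-dimethoxytoluene) | COc1cccc(OC)c1C | starting material
5 | 2-(3,5-dimethoxy-4-methylphenyl)-4,4,5,5-tetramethyl-1,3,2-dioxaborolane | COc1cc(B2OC(C)(C)C(C)(C)O2)cc(OC)c1C | intermediate (not isolated)
6 | 3,5-dimethoxy-4-methylphenol | COc1cc(O)cc(OC)c1C | intermediate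
7 | 3-bromo-6-[(3,5-dimethoxy-4-methylphenoxy)methyl]-4-methoxy-2H-pyran-2-one | COc1cc(COc2cc(OC)c(C)c(OC)c2)oc(=O)c1Br | intermediate
8 | 6-[(3,5-dimethoxy-4-methylphenoxy)methyl]-4-methoxy-3-methyl-2H-pyran-2-one | COc1cc(COc2cc(OC)c(C)c(OC)c2)oc(=O)c1C | intermediate
9 | methyl (2E)-6-(3,5-dimethoxy-4-methylphenoxy)-3-methoxy-2-methyl-5-oxohex-2-enoate | COC(=O)/C(C)=C(OC)\CC(=O)COc1cc(OC)c(C)c(OC)c1 | intermediate (not isolated)
10 | 2-(3,5-dimethoxy-4-methylphenoxy)-5-methoxy-4-methylbenzene-1,3-diol | COc1cc(O)c(Oc2cc(OC)c(C)c(OC)c2)c(O)c1C | intermediate
11 | 1-[3-(2-acetyl-3,5-dimethoxy-4-methylphenoxy)-2,4-dihydroxy-6-methoxy-5-methylphenyl]ethan-1-one | COc1cc(Oc2c(O)c(C)c(OC)c(C(C)=O)c2O)c(C(C)=O)c(OC)c1C | intermediate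
12 | leprolomin, 1-[3-(2-acetyl-3-hydroxy-5-methoxy-4-methylphenoxy)-2,4-dihydroxy-6-methoxy-5-methylphenyl]ethan-1-one | COc1cc(Oc2c(O)c(C)c(OC)c(C(C)=O)c2O)c(C(C)=O)c(O)c1C | target

## Step count and risk

Total: 8 steps. Longest linear sequence: 7 steps (steps 1, 2, 4, 5, 6, 7, 8); step 3 is the convergent branch.

**Step 6 (key step).** The C1' carbanion is stabilised and secondary, and the ester it must attack is a vinylogous carbonate that is further deactivated whenever the C5' methylene is deprotonated. At the temperature needed, retro-Claisen cleavage of 9 at the C6' ketone by methoxide, or loss of the aryloxide from the CH2–OAr carbon, may outrun ring closure.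

The fallback forms the aryl–oxygen bond by coupling and uses the pyrone ring transformation only in its parent form. It sets out from 2 and 6 and comes back at 10.
- Suzuki–Miyaura methylation of 2 (trimethylboroxine, Pd(PPh3)4, K2CO3, dioxane) would give 4-methoxy-3,6-dimethyl-2H-pyran-2-one F1.
- NaOMe in MeOH at 185 °C, where the nucleophile is the unsubstituted 6-methyl carbon, would give 5-methoxy-4-methylbenzene-1,3-diol F2.
- Chloromethyl methyl ether and iPr2NEt would give 1-methoxy-3,5-bis(methoxymethoxy)-2-methylbenzene F3.
- Lithiation with n-BuLi between the two acetal oxygens and quenching with iodine would give 2-iodo-5-methoxy-1,3-bis(methoxymethoxy)-4-methylbenzene F4.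
- Ullmann coupling of F4 with phenol 6 (CuI, picolinic acid, K3PO4, DMSO, 100 °C) would give 2-(3,5-dimethoxy-4-methylphenoxy)-5-methoxy-1,3-bis(methoxymethoxy)-4-methylbenzene F5.
- HCl in MeOH would remove both acetals and return 10.

**Step 7.** Acetylation of ring A next to the bulky, twisted diaryl ether may stall after ring B has reacted. O-acylation of the ring B phenols, or Lewis-acid demethylation next to the new ketones, may also consume material.

The fallback changes the electrophile to a nitrile, which cannot O-acylate and needs only a mild Lewis acid. It sets out from 10 and comes back at 11. A Houben–Hoesch reaction (MeCN, ZnCl2, HCl gas, Et2O, 0 °C) would precipitate the bis-ketiminium salt 1-[3-(2-ethanimidoyl-3,5-dimethoxy-4-methylphenoxy)-2,4-dihydroxy-6-methoxy-5-methylphenyl]ethan-1-imine dihydrochloride F6, and warm water would hydrolyse it to 11.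

**Step 8.** Chemoselectivity may be lost through cleavage of the ring B methoxy group at C4', which has the same local environment (acetyl on one side, methyl on the other) as the ring A group to be removed. The only difference is the prior chelation of the ring B carbonyl.

The fallback breaks the symmetry of ring A before any ketone is present. It sets out from 10 and comes back at 12. NaSEt in DMF at 120 °C would remove one of the two equivalent ring A methyl groups, ring B being protected as its electron-rich bis-phenoxide and ring A stopping at the mono-phenoxide, to give 2-(3-hydroxy-5-methoxy-4-methylphenoxy)-5-methoxy-4-methylbenzene-1,3-diol F7. Acetylation with Ac2O and BF3·OEt2 would then go ortho to the free ring A hydroxyl through the boron chelate, and at C5' of ring B, to give 12 directly.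

**Step 2.** Over-bromination to the dibromomethyl compound and ionic ring bromination at C5 may compete with the radical chain.

The fallback replaces radical halogenation and Williamson alkylation by oxidation and a Mitsunobu reaction. It sets out from 2 and comes back at 7. Oxidation of the 6-methyl group with SeO2 (dioxane, 160 °C, sealed) would give 3-bromo-4-methoxy-2-oxo-2H-pyran-6-carbaldehyde F8. NaBH4 in MeOH at 0 °C would give 3-bromo-6-(hydroxymethyl)-4-methoxy-2H-pyran-2-one F9. Mitsunobu etherification of F9 with phenol 6 (PPh3, diisopropyl azodicarboxylate, THF) would give 7.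

## Further compounds

F1 | step 6 | 4-methoxy-3,6-dimethyl-2H-pyran-2-one | COc1cc(C)oc(=O)c1C
F2 | step 6 | 5-methoxy-4-methylbenzene-1,3-diol | COc1cc(O)cc(O)c1C
F3 | step 6 | 1-methoxy-3,5-bis(methoxymethoxy)-2-methylbenzene | COCOc1cc(OCOC)c(C)c(OC)c1
F4 | step 6 | 2-iodo-5-methoxy-1,3-bis(methoxymethoxy)-4-methylbenzene | COCOc1cc(OC)c(C)c(OCOC)c1I
F5 | step 6 | 2-(3,5-dimethoxy-4-methylphenoxy)-5-methoxy-1,3-bis(methoxymethoxy)-4-methylbenzene | COCOc1cc(OC)c(C)c(OCOC)c1Oc1cc(OC)c(C)c(OC)c1
F6 | step 7 | 1-[3-(2-ethanimidoyl-3,5-dimethoxy-4-methylphenoxy)-2,4-dihydroxy-6-methoxy-5-methylphenyl]ethan-1-imine dihydrochloride | COc1cc(Oc2c(O)c(C)c(OC)c(C(C)=[NH2+])c2O)c(C(C)=[NH2+])c(OC)c1C.[Cl-].[Cl-]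
F7 | step 8 | 2-(3-hydroxy-5-methoxy-4-methylphenoxy)-5-methoxy-4-methylbenzene-1,3-diol | COc1cc(O)c(Oc2cc(O)c(C)c(OC)c2)c(O)c1C
F8 | step 2 | 3-bromo-4-methoxy-2-oxo-2H-pyran-6-carbaldehyde | COc1cc(C=O)oc(=O)c1Br
F9 | step 2 | 3-bromo-6-(hydroxymethyl)-4-methoxy-2H-pyran-2-one | COc1cc(CO)oc(=O)c1Br
A1 | alternative 1 | 1-(2,6-dihydroxy-4-methoxy-3-methylphenyl)ethan-1-one | COc1cc(O)c(C(C)=O)c(O)c1C
A2 | alternative 1 | 1-[2,4-bis(benzyloxy)-3-bromo-6-methoxy-5-methylphenyl]ethan-1-one | CC(=O)c1c(OCc2ccccc2)c(Br)c(OCc2ccccc2)c(C)c1OC
A3 | alternative 1 | 1-[3-(2-acetyl-3-hydroxy-5-methoxy-4-methylphenoxy)-2,4-bis(benzyloxy)-6-methoxy-5-methylphenyl]ethan-1-one | COc1cc(Oc2c(OCc3ccccc3)c(C)c(OC)c(C(C)=O)c2OCc2ccccc2)c(C(C)=O)c(O)c1C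
A4 | alternative 2 | methyl 2-(3,5-dimethoxy-4-methylphenoxy)acetate | COC(=O)COc1cc(OC)c(C)c(OC)c1
A5 | alternative 2 | 4-methoxy-3,6-dimethyl-2H-pyran-2-one | COc1cc(C)oc(=O)c1C
A6 | alternative 2 | methyl (4E)-2-(3,5-dimethoxy-4-methylphenoxy)-5-methoxy-4-methyl-3,7-dioxooct-4-enoate (racemic at C2) | COC(=O)C(Oc1cc(OC)c(C)c(OC)c1)C(=O)/C(C)=C(OC)\CC(C)=O
A7 | alternative 2 | 1-[3-(3,5-dimethoxy-4-methylphenoxy)-2,4-dihydroxy-6-methoxy-5-methylphenyl]ethan-1-one | COc1cc(Oc2c(O)c(C)c(OC)c(C(C)=O)c2O)cc(OC)c1C
A8 | alternative 3 | 1-(4,6-dihydroxy-2-methoxy-3-methylphenyl)ethan-1-one | COc1c(C)c(O)cc(O)c1C(C)=O
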